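The constant to read from the two earlier runs is a clock for the partner.

the same everywhere: free catalyst 1 mol%; racemization catalyst 1 mol%
- ochre: left-handed substrate 0.018 M; right-handed substrate 0.018 M; partner 2 equiv; run made earlier
- green: left-handed substrate 0.027 M; right-handed substrate 0.027 M; partner 2 equiv; run made earlier
- flask: left-handed substrate 0.036 M; right-handed substrate 0.036 M; partner 2.00 equiv; time 2.0 min

| run | time / min | left-handed product / % |
|---|---|---|
| ochre | 0.500 | 15 |
| ochre | 0.667 | 18 |
| ochre | 0.833 | 22 |
| ochre | 1.00 | 23 |
| ochre | 1.33 | 33 |
| ochre | 2.00 | 38 |
| ochre | 2.50 | 42 |
| green | 0.500 | 30 |
| green | 0.667 | 30 |
| green | 0.833 | 35 |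
| green | 1.00 | 40 |
| green | 1.33 | 46 |
| green | 2.00 | 56 |
| green | 2.50 | 65 |

(readings scatter by 2 percentage points)

- time up to 2.0 min at which left-handed product stands highest
- the amount of left-handed product, in percent of the left-handed substrate and right-handed substrate together charged, at that time

- free catalyst is single-handed; left-handed substrate and right-handed substrate are mirror images of each other, charged as a racemate, each of them at the stated concentration

The readings look contradictory: the left-handed substrate is half of the racemate, yet the green run reads 65% left-handed product after 2.50 min, more than that half. So right-handed substrate must be passing into left-handed substrate, and the two are reckoned here as one pool, u being its fraction of the charge. At 2.00 equiv on the left-handed substrate, partner matches that pool one to one. If the free catalyst stays constant and the left-handed share of the pool stays nearly frozen, partner and pool fall together, second order in u, and the ratio of product to remaining pool grows in a straight line with time.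

The last readings give slopes of 0.290 min⁻¹ for ochre and 0.743 min⁻¹ for green, a ratio of 2.56 as read, carrying the scatter of both readings, against 2.25 for the squared concentration. Scaled by that square and averaged, they give 1.24 min⁻¹ for this flask: the partner clock, the pseudo-first-order fraction of partner used per minute while the pool stands whole. This reckoning gives 71.3% left-handed product in this flask at 2.0 min, still rising.

The forecast says 75% at 2 min, higher than this reckoning, on its ground that “2.0 min there corresponds to about 3.5 min of green”; the two part in the curve laid through green, since the forecast continues green as a first-order curve.

The flask gives 67.3% at 2.00 min, 7.7 percentage points below the forecast, with right-handed product at 3.24%.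

    partner + free catalyst + right-handed substrate → free catalyst + right-handed product (k = 59.0 M⁻² s⁻¹)
    partner + free catalyst + left-handed substrate → free catalyst + left-handed product (k = 2000 M⁻² s⁻¹)
    left-handed substrate + racemization catalyst ⇌ right-handed substrate + racemization catalyst, rate k3*[racemization catalyst]*[left-handed substrate] forward; the back reaction follows from the equilibrium constant (k = 51.0 M⁻¹ s⁻¹)

The neighbour flask with 0.500 equiv of partner has this flask's substrate and catalyst charges and ends with 77.0% of the pool unreacted, and the partner clock of 1.24 min⁻¹, applied to its partner as a pseudo-first-order constant, gives 8.37% of that partner left at 2.00 min. That neighbour flask ends with 7.86% of its partner.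

The data were computed for an exercise, noise included.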